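**Retrosynthetic overview**
- Structural feature: ring A (C4a, C5, C6, C7, C8, C8a) is fused to the pyranone ring C along C4a–C8a. This ring alkene and an exocyclic C8=C7 enol ether together make a 1,3-diene, and C5–C6 is a vicinally dioxygenated two-carbon unit.
- Key disconnection: C4a–C5 and C6–C7. This is a retro-(4+2) of a tetrahydro ring A into a 6-aryl-2-(1-benzyloxy-2-methoxyvinyl)-4-pyranone and vinylene carbonate. The four sp3 carbons are flattened afterwards by removing four hydrogens.
- Diene: C7 is added by formylation and O-methylation of the benzyloxymethyl side chain of a 2,6-disubstituted 4-pyranone. O8 stays distinct from the other oxygens as its benzyl ether.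
- Pyranone: cyclodehydration of a 1,3,5-triketone assembled by two Claisen-type acylations (aryl methyl ketone, acetate ester, benzyloxyacetate ester).
- Ring order: ring B is bought, ring C closes in step 3, ring A closes in step 6 and is aromatised in step 7. The route ends with carbonate opening, methylation at O5 and O6, and debenzylation at O8.

Key step: step 6

Remark: flavone numbering (O1, C2, C3, C4, C4a, C5–C8, C8a) is used for the corresponding atoms of all intermediates.
Assumption: 7 is drawn as its Z enol although it should equilibrate with the aldehyde tautomer. Compounds 10 and 11 are racemic, with one enantiomer drawn. The target has no stereocentre.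

**Step 1**
Reactants: 1 3',4',5'-trimethoxyacetophenone; 2 ethyl acetate
Product: 3 1-(3,4,5-trimethoxyphenyl)butane-1,3-dione
Conditions: NaH (2.2 equiv), 2 (3 equiv), THF, 0 °C → reflux; 1 M HCl
Reagents that add atoms: none
Why: Crossed Claisen condensation in which the sodium enolate of 1 attacks the ester 2 and irreversible deprotonation of the 1,3-diketone pulls the equilibrium to the product.

**Step 2**
Reactants: 3 1-(3,4,5-trimethoxyphenyl)butane-1,3-dione; 4 methyl 2-(benzyloxy)acetate
Product: 5 6-(benzyloxy)-1-(3,4,5-trimethoxyphenyl)hexane-1,3,5-trione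
Conditions: LDA (2.1 equiv per 3), THF, −78 → 0 °C; 4 (0.5 equiv per 3), −78 °C → rt; 1 M HCl; surplus 3 recovered
Reagents that add atoms: none
Why: Terminal acylation of a 1,3-diketone dianion, in which the second deprotonation can only occur at the CH3 group, the resulting carbanion attacks the inductively activated alkoxyacetate ester faster than it enolises it, and the second equivalent of dianion absorbs the acidic proton of the triketone.

**Step 3**
Reactants: 5 6-(benzyloxy)-1-(3,4,5-trimethoxyphenyl)hexane-1,3,5-trione
Product: 6 2-[(benzyloxy)methyl]-6-(3,4,5-trimethoxyphenyl)-4H-pyran-4-one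
Conditions: p-TsOH·H2O (10 mol %), toluene, reflux, Dean–Stark trap
Reagents that add atoms: none
Why: Acid-catalysed cyclodehydration of a 1,3,5-triketone (6-exo-trig attack of a terminal enol oxygen on the other terminal carbonyl, then loss of water), which gives the same 4-pyranone from either direction and uses an acid too mild to cleave the benzyl ether.

**Step 4**
Reactants: 6 2-[(benzyloxy)methyl]-6-(3,4,5-trimethoxyphenyl)-4H-pyran-4-one
Product: 7 2-[(Z)-1-(benzyloxy)-2-hydroxyvinyl]-6-(3,4,5-trimethoxyphenyl)-4H-pyran-4-one
Conditions: LiHMDS (2.2 equiv), THF, −78 °C; HCO2Et (3 equiv), −78 → 0 °C; cold 1 M HCl to pH 4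
Reagents that add atoms: ethyl formate, CCOC=O
Why: Vinylogous Claisen formylation, in which the hindered amide base deprotonates the CH2 between the benzyloxy group and the pyranone (gamma position of the vinylogous ester), the extended enolate reacts at the exocyclic carbon because this restores the pyranone, and the second equivalent of base holds the product as its stabilised enolate.

**Step 5**
Reactants: 7 2-[(Z)-1-(benzyloxy)-2-hydroxyvinyl]-6-(3,4,5-trimethoxyphenyl)-4H-pyran-4-one
Product: 8 2-[(Z)-1-(benzyloxy)-2-methoxyvinyl]-6-(3,4,5-trimethoxyphenyl)-4H-pyran-4-one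
Conditions: Me2SO4 (1.2 equiv), K2CO3 (1.5 equiv), DMF, 0 °C → rt; chromatography
Reagents that add atoms: dimethyl sulfate, COS(=O)(=O)OC
Why: O-alkylation of a hydroxymethylene enolate with a hard electrophile in a dipolar aprotic solvent (the tactic of beta-methoxyacrylate synthesis), where C-methylation would create a quaternary carbon and is disfavoured, and the freely rotating delocalised enolate should react from its extended form with O7 anti to C8a and potassium bridged to the benzyloxy oxygen, which sets the Z alkene; any E isomer is separated.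

**Step 6**
Reactants: 8 2-[(Z)-1-(benzyloxy)-2-methoxyvinyl]-6-(3,4,5-trimethoxyphenyl)-4H-pyran-4-one; 9 vinylene carbonate
Product: 10 rac-8-(benzyloxy)-7-methoxy-2-(3,4,5-trimethoxyphenyl)-4a,5,6,7-tetrahydro-4H-chromen-4-one 5,6-cyclic carbonate (endo adduct; H-4a/H-5/H-6/H-7 all cis; double bond at C8=C8a)
Conditions: 9 (15 equiv, neat), BHT (5 mol %), Ar, sealed silylated glass tube, 170 °C; excess 9 distilled off in vacuo
Reagents that add atoms: none
Why: Proposed new method: on heating, the pyranone ring alkene C4a=C8a and the exocyclic enol ether C8=C7 of 8 should act as one s-cis diene and add suprafacially to the C=C of 9 in a concerted thermal (4+2) cycloaddition that forms C4a–C5 and C6–C7 and leaves the remaining double bond at C8=C8a. The closest known reaction types are the Diels–Alder reactions of 2-vinyl- and 2-styrylchromones, which use the same ring-alkene-plus-vinyl diene but with maleimide-class dienophiles, and the thermal additions of vinylene carbonate to 1,4-dioxygenated butadienes and furans; pairing a monocyclic 2-vinyl-4-pyranone with this sluggish dienophile is untested, and the case for it is that the push-pull substitution (donors O1, O8 and O7, acceptor C4=O at the C4a terminus) narrows the frontier-orbital gap of the diene so that the ambiphilic enediol carbonate can engage either orbital pair. Ring A closes as a six-membered carbocycle by intermolecular two-bond annulation onto the C4a–C8a edge of ring C, and the five-membered carbonate arrives already closed and cis-fused at C5–C6. C5 and C6 are cis because the geometry of the cyclic dienophile is retained, H-4a and H-7 become cis because C4 and the methoxyl both occupy outside positions of the s-cis diene (fixed by the ring and by the Z enol ether), and endo approach of the carbonate places all four hydrogens on one face; the adduct is racemic and all four centres are erased in step 7, so exo adduct is equally usable. The selectivity that counts is cross-addition through the ring alkene: the Z geometry leaves only hydrogens on the inside positions so the s-cis conformer is reachable, the symmetry of 9 removes any regiochemical question, the large excess of 9 outcompetes self-dimerisation of 8, and BHT restrains radical polymerisation of 9. Acid- and base-free glass is specified because H-4a lies alpha to C4=O and anti to the C5 carbonate oxygen, so traces of base would start beta-elimination.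

**Step 7**
Reactants: 10 rac-8-(benzyloxy)-7-methoxy-2-(3,4,5-trimethoxyphenyl)-4a,5,6,7-tetrahydro-4H-chromen-4-one 5,6-cyclic carbonate
Product: 12 8-(benzyloxy)-5,6-(carbonyldioxy)-7-methoxy-2-(3,4,5-trimethoxyphenyl)-4H-chromen-4-one, via cis-5,6-dihydroflavone carbonate 11 (not isolated)
Conditions: DDQ (2.3 equiv), anhydrous toluene, rt → 60 °C, Ar; precipitated hydroquinone filtered off, short silica plug
Reagents that add atoms: none
Why: Quinone dehydrogenation as used to aromatise Diels–Alder adducts of 2-vinylchromones, in which hydride loss from C7–H (allylic to the C8=C8a bis-enol ether and alpha to OMe) followed by proton loss from C4a should give 11, a second hydride/proton pair leaves from C5–H and C6–H through an arenium ion stabilised by O1 and the 7-methoxyl, and the anhydrous medium without added acid or base is chosen so that elimination of carbonate, methanol or benzyl alcohol and oxidative debenzylation stay slow; all four stereocentres vanish.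

**Step 8**
Reactants: 12 8-(benzyloxy)-5,6-(carbonyldioxy)-7-methoxy-2-(3,4,5-trimethoxyphenyl)-4H-chromen-4-one
Product: 14 8-(benzyloxy)-5,6,7-trimethoxy-2-(3,4,5-trimethoxyphenyl)-4H-chromen-4-one, via catechol 13 (not isolated)
Conditions: K2CO3 (0.2 equiv), MeOH, 0 °C → rt, Ar; concentrate; MeI (5 equiv), K2CO3 (4 equiv), DMF, 40 °C, Ar
Reagents that add atoms: iodomethane, CI
Why: Base-catalysed transesterification opens the reactive aryl cyclic carbonate to the catechol and dimethyl carbonate, and Williamson methylation with excess reagent under argon then caps both phenols, including the hydrogen-bonded 5-OH, before the electron-rich catechol can autoxidise.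

**Step 9**
Reactants: 14 8-(benzyloxy)-5,6,7-trimethoxy-2-(3,4,5-trimethoxyphenyl)-4H-chromen-4-one
Product: 15 8-hydroxy-5,6,7-trimethoxy-2-(3,4,5-trimethoxyphenyl)-4H-chromen-4-one (8-hydroxy-5,6,7,3',4',5'-hexamethoxyflavone)
Conditions: H2 (1 atm), 10% Pd/C, EtOAc–MeOH, rt
Reagents that add atoms: none
Why: Catalytic hydrogenolysis of an aryl benzyl ether, which is faster than reduction of the flavone C2=C3 bond and leaves all six methyl ethers intact, including the Lewis-acid-labile 5-OMe.

**Compound list**
1 | 3',4',5'-trimethoxyacetophenone | CC(=O)c1cc(OC)c(OC)c(OC)c1 | starting material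
2 | ethyl acetate | CCOC(C)=O | starting material
3 | 1-(3,4,5-trimethoxyphenyl)butane-1,3-dione | CC(=O)CC(=O)c1cc(OC)c(OC)c(OC)c1 | intermediate
4 | methyl 2-(benzyloxy)acetate | COC(=O)COCc1ccccc1 | starting material
5 | 6-(benzyloxy)-1-(3,4,5-trimethoxyphenyl)hexane-1,3,5-trione | O=C(COCc1ccccc1)CC(=O)CC(=O)c1cc(OC)c(OC)c(OC)c1 | intermediate
6 | 2-[(benzyloxy)methyl]-6-(3,4,5-trimethoxyphenyl)-4H-pyran-4-one | O=c1cc(COCc2ccccc2)oc(-c2cc(OC)c(OC)c(OC)c2)c1 | intermediate
7 | 2-[(Z)-1-(benzyloxy)-2-hydroxyvinyl]-6-(3,4,5-trimethoxyphenyl)-4H-pyran-4-one | O/C=C(\OCc1ccccc1)c1cc(=O)cc(-c2cc(OC)c(OC)c(OC)c2)o1 | intermediate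
8 | 2-[(Z)-1-(benzyloxy)-2-methoxyvinyl]-6-(3,4,5-trimethoxyphenyl)-4H-pyran-4-one | CO/C=C(\OCc1ccccc1)c1cc(=O)cc(-c2cc(OC)c(OC)c(OC)c2)o1 | intermediate
9 | vinylene carbonate (1,3-dioxol-2-one) | O=C1OC=CO1 | starting material
10 | rac-8-(benzyloxy)-7-methoxy-2-(3,4,5-trimethoxyphenyl)-4a,5,6,7-tetrahydro-4H-chromen-4-one 5,6-cyclic carbonate, H-4a/H-5/H-6/H-7 all cis | O=C1O[C@@H]2[C@H](O1)[C@H](OC)C(OCc3ccccc3)=C3OC(-c4cc(OC)c(OC)c(OC)c4)=CC(=O)[C@H]23 | intermediate
11 | rac-cis-8-(benzyloxy)-7-methoxy-2-(3,4,5-trimethoxyphenyl)-5,6-dihydro-4H-chromen-4-one 5,6-cyclic carbonate | O=C1O[C@@H]2[C@H](O1)C(OC)=C(OCc3ccccc3)c3oc(-c4cc(OC)c(OC)c(OC)c4)cc(=O)c32 | intermediate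
12 | 8-(benzyloxy)-5,6-(carbonyldioxy)-7-methoxy-2-(3,4,5-trimethoxyphenyl)-4H-chromen-4-one | O=C1Oc2c(O1)c(OC)c(OCc3ccccc3)c3oc(-c4cc(OC)c(OC)c(OC)c4)cc(=O)c23 | intermediate
13 | 8-(benzyloxy)-5,6-dihydroxy-7-methoxy-2-(3,4,5-trimethoxyphenyl)-4H-chromen-4-one | COc1c(O)c(O)c2c(=O)cc(-c3cc(OC)c(OC)c(OC)c3)oc2c1OCc1ccccc1 | intermediate
14 | 8-(benzyloxy)-5,6,7-trimethoxy-2-(3,4,5-trimethoxyphenyl)-4H-chromen-4-one | COc1c(OC)c(OC)c2c(=O)cc(-c3cc(OC)c(OC)c(OC)c3)oc2c1OCc1ccccc1 | intermediate
15 | 8-hydroxy-5,6,7,3',4',5'-hexamethoxyflavone | COc1cc(-c2cc(=O)c3c(OC)c(OC)c(OC)c(O)c3o2)cc(OC)c1OC | target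

Total step count: 9. Longest linear sequence: 9 steps (1 → 15).

**Steps most likely to fail**

**Step 6 (labelled step).**
- Risk: the cycloaddition may not start. Breaking the cross-conjugated pyranone costs energy and the dienophile is sluggish. Thermal decay of the enol ether, self-dimerisation of the diene or polymerisation of the dienophile may then consume the material first.
- Fallback: known chemistry only, setting out from 1 and returning at 15; ring A is bought instead of built. Claisen carbethoxylation of 1 (diethyl carbonate, NaH, THF, reflux) gives ethyl 3-oxo-3-(3,4,5-trimethoxyphenyl)propanoate F1. Thermal Mentzer chromone synthesis with commercial 3,4,5-trimethoxyphenol (diphenyl ether, about 240 °C) gives 5,6,7-trimethoxy-2-(3,4,5-trimethoxyphenyl)-4H-chromen-4-one F2. Electrophilic bromination (NBS, MeCN, rt) should go to C8, the only open position of ring A, which is activated by O1, the 7-methoxyl and the 5-methoxyl. This gives 8-bromo-5,6,7-trimethoxy-2-(3,4,5-trimethoxyphenyl)-4H-chromen-4-one F3. Miyaura borylation (B2pin2, Pd(OAc)2, SPhos, KOAc, dioxane, 90 °C) gives the 8-pinacolboronate of the hexamethoxyflavone F4. Oxidation with NaBO3 (THF–H2O, rt) then delivers 15.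

**Step 7.**
- Risk: eliminative aromatisation may outrun hydride abstraction. Beta-elimination of the C5 carbonate oxygen, or loss of methanol or benzyl alcohol after a 1,3-hydrogen shift, would strip an oxygen from ring A. Oxidative loss of the benzyl group is a lesser danger.
- Fallback: sets out from 8 and returns at 12. The missing oxidation level is placed in the dienophile, so no oxidant is needed. Commercial ethylene carbonate is photochlorinated exhaustively (Cl2, hν, neat, 80 °C) to 4,4,5,5-tetrachloro-1,3-dioxolan-2-one F5. Zinc dust (Et2O, cat. DMF) dechlorinates it to 4,5-dichloro-1,3-dioxol-2-one F6, a known dienophile whose adducts serve as masked 1,2-diketones. Heating 8 with F6 as in step 6, with 2,6-di-tert-butylpyridine as acid trap, should give the 5,6-dichloro analogue of the tetrahydro adduct F7. In it C5 and C6 already stand at the catechol level. Loss of hydrogen chloride across C4a–C5 and across C7–C6 then aromatises ring A with all four oxygens kept and gives 12.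

**Step 4.**
- Risk: formylation at this hindered, alkoxy-substituted carbon may be eroded in four ways. These are proton transfer from the more acidic product to unreacted enolate, attack of base or ethoxide on the pyranone ring, base-induced decay of the formate, and deformylation during work-up.
- Fallback: sets out from 6 and returns at 7. It replaces enolate chemistry with neutral aminomethylenation, a reaction type known for 2-methyl-4-pyranones with amide acetals. Heating 6 with tert-butoxybis(dimethylamino)methane (toluene, 110 °C) should give 2-[(Z)-1-(benzyloxy)-2-(dimethylamino)vinyl]-6-(3,4,5-trimethoxyphenyl)-4H-pyran-4-one F8. Mild hydrolysis (1 M HCl, THF, rt) converts it into 7.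

**Further compounds**
F1 | step 6 | ethyl 3-oxo-3-(3,4,5-trimethoxyphenyl)propanoate | CCOC(=O)CC(=O)c1cc(OC)c(OC)c(OC)c1
F2 | step 6 | 5,6,7-trimethoxy-2-(3,4,5-trimethoxyphenyl)-4H-chromen-4-one | COc1cc(-c2cc(=O)c3c(OC)c(OC)c(OC)cc3o2)cc(OC)c1OC
F3 | step 6 | 8-bromo-5,6,7-trimethoxy-2-(3,4,5-trimethoxyphenyl)-4H-chromen-4-one | COc1cc(-c2cc(=O)c3c(OC)c(OC)c(OC)c(Br)c3o2)cc(OC)c1OC
F4 | step 6 | 5,6,7-trimethoxy-8-(4,4,5,5-tetramethyl-1,3,2-dioxaborolan-2-yl)-2-(3,4,5-trimethoxyphenyl)-4H-chromen-4-one | COc1cc(-c2cc(=O)c3c(OC)c(OC)c(OC)c(B4OC(C)(C)C(C)(C)O4)c3o2)cc(OC)c1OC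
F5 | step 7 | 4,4,5,5-tetrachloro-1,3-dioxolan-2-one | O=C1OC(Cl)(Cl)C(Cl)(Cl)O1
F6 | step 7 | 4,5-dichloro-1,3-dioxol-2-one (dichlorovinylene carbonate) | O=C1OC(Cl)=C(Cl)O1
F7 | step 7 | rac-8-(benzyloxy)-5,6-dichloro-7-methoxy-2-(3,4,5-trimethoxyphenyl)-4a,5,6,7-tetrahydro-4H-chromen-4-one 5,6-cyclic carbonate (drawn as the carbonate-endo isomer, both chlorines cis to H-4a and H-7) | O=C1O[C@]2(Cl)[C@](Cl)(O1)[C@H](OC)C(OCc3ccccc3)=C3OC(-c4cc(OC)c(OC)c(OC)c4)=CC(=O)[C@H]23
F8 | step 4 | 2-[(Z)-1-(benzyloxy)-2-(dimethylamino)vinyl]-6-(3,4,5-trimethoxyphenyl)-4H-pyran-4-one | CN(C)/C=C(\OCc1ccccc1)c1cc(=O)cc(-c2cc(OC)c(OC)c(OC)c2)o1
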